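**Assumption:** (−)-epigallocatechin (1) is taken as a commercial bulk green-tea catechin, sold as the single (2R,3R) enantiomer.

## Retrosynthetic overview

1. All three rings (A, C, B) and both stereocentres (2R,3R) are bought intact in (−)-epigallocatechin 1. No ring is built and no stereocentre is created or touched.
2. Key disconnection: the 4'-O–CH3 bond. It is formed first, on unprotected 1, by a visible-light photoredox/cobalt methyl transfer from MeI 2, giving 3.
3. Second disconnection: the C3–O galloyl ester. The four remaining phenols are masked with BnBr 4 to give 5, which is esterified with tri-O-benzylgallic acid 6 to give 7.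
4. Last: global hydrogenolysis of the seven benzyl ethers gives the target 8.

## Route

**Step 1**
Reactants: 1, (−)-epigallocatechin [(2R,3R)-2-(3,4,5-trihydroxyphenyl)chromane-3,5,7-triol]; 2, methyl iodide
Product: 3, 4'-O-methyl-(−)-epigallocatechin [(2R,3R)-2-(3,5-dihydroxy-4-methoxyphenyl)chromane-3,5,7-triol]
Conditions: MeI (4 equiv), Ru(bpy)3Cl2·6H2O (1 mol%), Co(dmgH)2(py)Cl (10 mol%), NaOAc (2 equiv), degassed MeCN–H2O 1:1 (0.03 M), 450 nm LEDs, Ar, 20 °C, 12 h; stop at about 85% conversion; C18 / Sephadex LH-20
Reagents that add atoms: methyl iodide, CI (supplies CH3)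
Why: Proposed new method: a photoredox/cobalt "radical-sorting" SH2 O-methylation. Excited Ru(bpy)3 2+ is reductively quenched by proton-coupled electron transfer from the pyrogallol B ring only (about 0.42 V vs NHE at pH 7, against at least 0.8 V for the resorcinol-type A ring), giving the 4'-aryloxyl radical (weakest O–H, radical flanked by two H-bonding OH groups). Ru(I) reduces Co(II) to Co(I), which MeI methylates (SN2) to CH3–Co(III). The electrophilic 4'-O• then displaces Co(II) from the nucleophilic Co–CH3 carbon (SH2, roughly 25 kcal/mol downhill), closing a redox-neutral cycle in which acetate takes up HI. The spin-bearing ring carbons (C1', C3', C5') are all substituted, so O-attack is the open channel, and the product is no longer a pyrogallol, so it is not re-oxidised and the reaction stops at mono-methylation. The closest known reaction types are SH2 methyl transfer from iron-porphyrin or cobalamin methyl complexes to carbon radicals, and thiyl-radical SH2 on alkylcobaloximes. No stereocentre is touched.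

**Step 2**
Reactants: 3, 4'-O-methyl-(−)-epigallocatechin; 4, benzyl bromide
Product: 5, (2R,3R)-5,7-bis(benzyloxy)-2-[3,5-bis(benzyloxy)-4-methoxyphenyl]chroman-3-ol
Conditions: BnBr (4.4 equiv), K2CO3 (5 equiv), DMF, 0 °C to rt, N2, 16 h
Reagents that add atoms: benzyl bromide, BrCc1ccccc1 (four benzyl groups)
Why: Williamson etherification. Carbonate deprotonates only the four phenols, so the secondary 3-OH stays free, and the 4'-OMe group blocks the B-ring quinone-methide pathway by which catechins epimerise at C2 in base, so both stereocentres are preserved.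

**Step 3**
Reactants: 5, tetra-O-benzyl-4'-O-methyl-epigallocatechin; 6, 3,4,5-tris(benzyloxy)benzoic acid
Product: 7, (2R,3R)-5,7-bis(benzyloxy)-2-[3,5-bis(benzyloxy)-4-methoxyphenyl]chroman-3-yl 3,4,5-tris(benzyloxy)benzoate
Conditions: 6 (1.5 equiv), EDCI·HCl (2 equiv), DMAP (1 equiv), CH2Cl2, rt, 24 h
Reagents that add atoms: 3,4,5-tris(benzyloxy)benzoic acid, OC(=O)c1cc(OCc2ccccc2)c(OCc2ccccc2)c(OCc2ccccc2)c1 (supplies the acyl group; its OH is lost as water)
Why: Steglich esterification of the only free hydroxyl. Acylation occurs at oxygen, so the C3–O bond is not broken and the 3R configuration is retained.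

**Step 4**
Reactants: 7, hepta-O-benzyl-4'-O-methyl-epigallocatechin gallate
Product: 8, 4'-O-methyl-(−)-epigallocatechin-3-O-gallate [(2R,3R)-2-(3,5-dihydroxy-4-methoxyphenyl)-5,7-dihydroxychroman-3-yl 3,4,5-trihydroxybenzoate]
Conditions: H2 (1 atm), 20% Pd(OH)2/C, THF–MeOH 1:1, rt, 8 h; filter under Ar; Sephadex LH-20, lyophilise
Reagents that add atoms: none
Why: Catalytic hydrogenolysis cleaves the seven benzyl aryl ethers. The aryl methyl ether, the gallate ester and the chroman C2–O bond survive these mild conditions, as in benzyl-protected catechin gallate syntheses, and no stereocentre is affected.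

## Compound list

1 | (−)-epigallocatechin, (2R,3R)-2-(3,4,5-trihydroxyphenyl)chromane-3,5,7-triol | Oc1cc([C@H]2Oc3cc(O)cc(O)c3C[C@H]2O)cc(O)c1O | starting material
2 | methyl iodide | CI | starting material
3 | 4'-O-methyl-(−)-epigallocatechin, (2R,3R)-2-(3,5-dihydroxy-4-methoxyphenyl)chromane-3,5,7-triol | COc1c(O)cc([C@H]2Oc3cc(O)cc(O)c3C[C@H]2O)cc1O | intermediate
4 | benzyl bromide | BrCc1ccccc1 | starting material
5 | (2R,3R)-5,7-bis(benzyloxy)-2-[3,5-bis(benzyloxy)-4-methoxyphenyl]chroman-3-ol | COc1c(OCc2ccccc2)cc([C@H]2Oc3cc(OCc4ccccc4)cc(OCc4ccccc4)c3C[C@H]2O)cc1OCc1ccccc1 | intermediate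
6 | 3,4,5-tris(benzyloxy)benzoic acid | OC(=O)c1cc(OCc2ccccc2)c(OCc2ccccc2)c(OCc2ccccc2)c1 | starting material
7 | (2R,3R)-5,7-bis(benzyloxy)-2-[3,5-bis(benzyloxy)-4-methoxyphenyl]chroman-3-yl 3,4,5-tris(benzyloxy)benzoate | COc1c(OCc2ccccc2)cc([C@H]2Oc3cc(OCc4ccccc4)cc(OCc4ccccc4)c3C[C@H]2OC(=O)c2cc(OCc3ccccc3)c(OCc3ccccc3)c(OCc3ccccc3)c2)cc1OCc1ccccc1 | intermediate
8 | 4'-O-methyl-(−)-epigallocatechin-3-O-gallate | COc1c(O)cc([C@H]2Oc3cc(O)cc(O)c3C[C@H]2OC(=O)c2cc(O)c(O)c(O)c2)cc1O | target

## Step count and risks

Total steps: 4. Longest linear sequence: 4 (1 → 3 → 5 → 7 → 8).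

Steps most likely to fail:

1. **Step 1 (proposed new photoredox/cobalt SH2 O-methylation).** The risks are semiquinone disproportionation to the o-quinone followed by dimerisation, cobalt-catalysed H2 evolution instead of methyl transfer, and some 3'-O-methyl isomer. Fallback (known chemistry, ionic instead of radical): acidity-controlled SN2 methylation of 1 with MeI (about 1 equiv) and K2CO3 in acetone under Ar. The central 4'-OH is the most acidic B-ring phenol and is expected to methylate preferentially; the regioisomer mixture is then separated by preparative HPLC.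
2. **Step 2 (tetra-O-benzylation).** The risks are C-benzylation of the electron-rich A ring at C6/C8 and incomplete alkylation. Fallback: switch to O-selective sulfonate masking of the phenols (2-nitrobenzenesulfonyl chloride, amine base). After step 3 the sulfonates are removed with PhSH/Cs2CO3, and the galloyl benzyl ethers are then hydrogenolysed, at the cost of one extra step.
3. **Step 4 (sevenfold hydrogenolysis).** The risks are incomplete debenzylation, opening of the benzylic C2–O bond, and air oxidation of the product pyrogallol. Fallback: an all-silyl strategy, with TBS ethers on the four A/B-ring phenols (TBSCl, imidazole) and 3,4,5-tris(TBSO)benzoyl chloride for the ester, followed by global fluoride deprotection (Et3N·3HF or TBAF/AcOH), which avoids hydrogenation altogether.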